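| flask | starting material | gas | remark | time |
|---|---|---|---|---|
| Tuesday's | 0.40 M | 110 mM (held) | run made earlier |  |
| flask | 0.80 M | 110 mM (held) |  | 8.0 min |
Tuesday's run (percent of the starting material charged)

| time / min | ring / % | starting material / % |
|---|---|---|
| 0.500 | 32 | 45 |
| 1.00 | 44 | 18 |
| 1.33 | 48 | 8 |
| 2.00 | 52 | 6 |
| 2.50 | 50 | 3 |

(readings scatter by 1.5 percentage points)
- percentages count the starting material that a species holds: one open dimer or side product counts as two
- at the start none of activator is dissolved
- candidate steps: starting material + activator -> activated form; activated form -> ring; starting material + activated form -> open dimer; gas <-> activator; starting material + ring -> side product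
1. ring at 8.0 min, in percent of the starting material charged
2. concentration of activator in solution at 8.0 min, in percent of saturation

- Tuesday's run is slow enough to read: its starting material shrinks by a factor 2.22 in the first 0.500 min and 2.50 in the next half minute, so I treat dissolved activator as steady and the fall as pseudo-first-order.
- If starting material destroys ring, making and loss both carry starting material, so ring gained per starting material consumed is (c − ring)/(c + ring).
- Between 32% ring, with 45% starting material left, and the plateau of 51.0%, Tuesday's run gains 0.422 per portion consumed around 41.5% ring, so I read c = 0.409 M, the ring ceiling, the ring concentration at which loss equals making.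
- With dissolved activator held as in Tuesday's run, the flask's first 0.40 M consumed should repeat that run and leave 0.204 M ring, with gain 0.334 at that point.
- Holding that gain over the remaining 0.400 M gives this rule's upper bound for the flask, 42.2%; the gain at that top, 0.0952, gives its lower bound, 30.3%, and both are estimates that carry the scatter of the reading of c.
- I commit to the middle, 36.3%; the forecast says 32% (26% to 38%), a central value inside my bracket but lower than my middle, since it holds that thinner activator “favours the second-order losses”, and 99.5% saturation (96% to 100%).

- The flask gives 34.6% ring,  inside the bracket and the forecast's range, and 100% saturation with 0% starting material at 8.00 min.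

    starting material + activator → activated form (k = 0.200 M⁻¹ s⁻¹)
    activated form → ring (k = 0.330 s⁻¹)
    starting material + activated form → open dimer (k = 0.0370 M⁻¹ s⁻¹)
    gas ⇌ activator, rate k4*(csat - [activator]) (kL = 3.50 s⁻¹)
    starting material + ring → side product (k = 0.0640 M⁻¹ s⁻¹)

- That ring in the flask is 0.276 M, below the ceiling of 0.409 M. A neighbouring flask charged with 0.48 M starting material, reckoned the same way, consumes 0.0800 M beyond Tuesday's amount, which gives 47.1% to 48.1% ring, and that flask gives 46.4%, 0.7 percentage points under the bracket.

Readings and results are simulated for substances that don't exist, noise included.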